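**Plan**

- Ring numbering: C1 (C=O between C2 and C6), C2 (OMe), C3 (H), C4 (C=O), C5 (Me), C6 (hexaprenyl). The retrosynthesis first removes the C1 oxygen (para-quinone back to the C4 phenol with H at C1). It then cuts the benzene ring at C3–C4, C1–C2 and C4–C5 and returns C6 from C1 to C4 (reverse Wolff shift). This leaves methoxyacetylene (C2–C3) and the acyclic diazo enone N2=C1H–C4(=O)–C6(hexaprenyl)=C5H–CH3.
- Enabling feature: in the six-membered ring the carbons C4, C1, C6 and C5 map onto a vinylketene whose carbonyl carbon is C4, the remaining edge C2(OMe)–C3(H) is a polarised ynol ether, and C1–H lies para to the C4 oxygen, so a single phenol oxidation gives the 1,4-dione.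
- Further cuts: C5=C6 (olefination with acetaldehyde), C6–C1' (alkylation of a three-carbon keto phosphonate by all-E hexaprenyl bromide), and C12'–C13' of the chain (allylic sulfone alkylation joining two C15 halves made from farnesol).
- Forward order: C15 + C15 to the C30 chain, chain onto the keto phosphonate, enone, diazo enone, then the only ring is closed last around the chain-bearing carbon and oxidised to the quinone.
- Stereochemistry: there are no stereocentres. Four E alkenes are those of (2E,6E)-farnesol and the fifth comes from an E-selective SeO2 hydroxylation. Later steps are chosen to leave alkene position and geometry alone, and the sp3 centres passed on the way are racemic and erased.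

Key step: step 15

Remark: "hexaprenyl" means the all-E 3,7,11,15,19,23-hexamethyltetracosa-2,6,10,14,18,22-hexaen-1-yl group. The E geometry written for the enone and the compounds derived from it is assumed as the expected major isomer; it is not transferred to the target.

**Route**

Step 1
Reactants: 1 (2E,6E)-farnesol
Product: 2 (2E,6E)-farnesyl bromide
Conditions: PBr3 (0.4 equiv), Et2O, −10 to 0 °C; used crude
Reagents that add atoms: phosphorus tribromide, BrP(Br)Br
Why: Bromination of a primary allylic alcohol with PBr3 at low temperature is an SN2-type displacement of the intermediate phosphite ester and should leave the position and E geometry of the neighbouring alkene unchanged.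

Step 2
Reactants: 2 (2E,6E)-farnesyl bromide
Product: 3 (2E,6E)-farnesyl phenyl sulfone
Conditions: PhSO2Na (1.3 equiv), DMF, 0 °C to rt
Reagents that add atoms: sodium benzenesulfinate, [Na+].[O-]S(=O)c1ccccc1
Why: S-alkylation of the sulfinate anion by the primary allylic bromide (SN2) in a dipolar aprotic solvent is the standard entry to allylic aryl sulfones and does not touch the alkenes.

Step 3
Reactants: 1 (2E,6E)-farnesol
Product: 4 (2E,6E)-farnesyl tert-butyldimethylsilyl ether
Conditions: TBSCl (1.1 equiv), imidazole (2 equiv), DMF, rt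
Reagents that add atoms: tert-butyldimethylsilyl chloride, CC(C)(C)[Si](C)(C)Cl
Why: Imidazole-promoted O-silylation of the primary alcohol gives a silyl ether that tolerates the oxidant, the sulfonyl carbanion and the hydride used later and is removed by fluoride.

Step 4
Reactants: 4 (2E,6E)-farnesyl tert-butyldimethylsilyl ether
Product: 5 (2E,6E,10E)-12-hydroxyfarnesyl tert-butyldimethylsilyl ether, that is (2E,6E,10E)-12-(tert-butyldimethylsilyloxy)-2,6,10-trimethyldodeca-2,6,10-trien-1-ol
Conditions: SeO2 (0.1 equiv), t-BuOOH (3 equiv), salicylic acid (0.1 equiv), CH2Cl2, 0 °C to rt; stopped at partial conversion, 4 recovered and recycled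
Reagents that add atoms: tert-butyl hydroperoxide, CC(C)(C)OO (terminal oxidant); selenium dioxide, O=[Se]=O (catalytic oxygen carrier)
Why: SeO2-catalysed allylic hydroxylation (ene reaction, then [2,3]-sigmatropic shift) attacks the most electron-rich terminal trisubstituted alkene at the methyl group trans to the chain, which sets the 10E geometry, while the 2,3-alkene is deactivated by its allylic silyloxy group.

Step 5
Reactants: 5 (2E,6E,10E)-12-hydroxyfarnesyl tert-butyldimethylsilyl ether
Product: 6 (2E,6E,10E)-12-bromofarnesyl tert-butyldimethylsilyl ether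
Conditions: CBr4 (1.2 equiv), PPh3 (1.25 equiv), CH2Cl2, −20 to 0 °C
Reagents that add atoms: carbon tetrabromide, BrC(Br)(Br)Br
Why: Appel bromination replaces the primary allylic hydroxyl through its alkoxyphosphonium salt by SN2 displacement under near-neutral conditions, so the silyl ether and the position and geometry of the alkene should be preserved.

Step 6
Reactants: 3 (2E,6E)-farnesyl phenyl sulfone; 6 (2E,6E,10E)-12-bromofarnesyl tert-butyldimethylsilyl ether
Product: 8 all-E C30 allylic sulfone, the tert-butyldimethylsilyl ether of 13-(phenylsulfonyl)hexaprenol (racemic at C13), via lithiated sulfone 7 (not isolated)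
Conditions: 3 (1.05 equiv), n-BuLi (1.05 equiv), THF, −78 °C; then 6, −78 to −20 °C
Reagents that add atoms: none
Why: Alkylation of the α-sulfonyl allylic carbanion at its α-carbon by the primary allylic bromide (SN2) forms the C12'–C13' bond of the chain without moving any alkene, and the new racemic centre is removed in the next step.

Step 7
Reactants: 8 all-E C30 allylic sulfone
Product: 9 all-E hexaprenyl tert-butyldimethylsilyl ether
Conditions: PdCl2[Ph2P(CH2)3PPh2] (5 mol %), LiBHEt3 (2.5 equiv), THF, 0 °C
Reagents that add atoms: none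
Why: In this palladium-catalysed reductive desulfonylation the divalent palladium precatalyst is reduced by the borohydride to zerovalent palladium, which ionises the allylic sulfone to a π-allyl complex that accepts hydride at its less substituted terminus, so the trisubstituted alkene should stay in place with its E geometry.

Step 8
Reactants: 9 all-E hexaprenyl tert-butyldimethylsilyl ether
Product: 10 all-E hexaprenol
Conditions: Bu4NF (1.2 equiv), THF, 0 °C to rt
Reagents that add atoms: none
Why: Fluoride-induced desilylation, driven by the strength of the Si–F bond, frees the primary allylic alcohol under conditions that are inert toward the six alkenes.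

Step 9
Reactants: 10 all-E hexaprenol
Product: 11 all-E hexaprenyl bromide
Conditions: PBr3 (0.4 equiv), Et2O, −10 to 0 °C; used at once
Reagents that add atoms: phosphorus tribromide, BrP(Br)Br
Why: As in step 1, low-temperature PBr3 bromination of a primary polyprenol proceeds by SN2-type displacement without allylic transposition or E/Z scrambling.

Step 10
Reactants: 12 diethyl (2-oxopropyl)phosphonate; 11 all-E hexaprenyl bromide
Product: 14 diethyl [1-(all-E-hexaprenyl)-2-oxopropyl]phosphonate (racemic), via sodium enolate 13 (not isolated)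
Conditions: 12 (2 equiv), NaH (1.9 equiv), THF, 0 °C; then 11, 0 °C to rt
Reagents that add atoms: none
Why: C-alkylation of the soft, doubly stabilised sodium enolate of the β-keto phosphonate by the primary allylic bromide (SN2) forms the C6–C1' bond, with excess nucleophile suppressing dialkylation, and the new racemic centre becomes sp2 in the next step.

Step 11
Reactants: 14 diethyl [1-(all-E-hexaprenyl)-2-oxopropyl]phosphonate; 15 acetaldehyde
Product: 17 (E)-3-(all-E-hexaprenyl)pent-3-en-2-one, via phosphonate anion 16 (not isolated)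
Conditions: NaH (1.0 equiv), THF, 0 °C; then MeCHO (5 equiv), 0 °C to rt, sealed vessel
Reagents that add atoms: none
Why: Horner–Wadsworth–Emmons olefination of the α-substituted phosphonate anion with the small unhindered aldehyde forms the C5=C6 bond and should favour the E isomer with acetyl trans to methyl, the geometry that later keeps the methyl group away from the ketene terminus.

Step 12
Reactants: 17 (E)-3-(all-E-hexaprenyl)pent-3-en-2-one
Product: 19 (E)-1,1,1-trifluoro-5-(all-E-hexaprenyl)hept-5-ene-2,4-dione, via lithium enolate 18 (not isolated)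
Conditions: LiN(SiMe3)2 (1.1 equiv), THF, −78 °C; CF3CO2CH2CF3 (1.2 equiv), −78 °C; cold dilute HCl/Et2O work-up; crude used directly
Reagents that add atoms: 2,2,2-trifluoroethyl trifluoroacetate, O=C(OCC(F)(F)F)C(F)(F)F
Why: Kinetic deprotonation of the enone at the acetyl methyl group by the hindered amide base at −78 °C gives the cross-conjugated enolate, whose Claisen-type C-acylation by the activated trifluoroacetate ester makes that carbon acidic enough for diazo transfer.

Step 13
Reactants: 19 (E)-1,1,1-trifluoro-5-(all-E-hexaprenyl)hept-5-ene-2,4-dione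
Product: 20 (E)-1-diazo-3-(all-E-hexaprenyl)pent-3-en-2-one
Conditions: MsN3 (1.5 equiv), Et3N (1.5 equiv), H2O (1 equiv), MeCN, rt; dilute aq. NaOH wash
Reagents that add atoms: methanesulfonyl azide, CS(=O)(=O)N=[N+]=[N-]
Why: Detrifluoroacetylative diazo transfer (Regitz-type transfer from the sulfonyl azide to the activated methylene, then loss of the trifluoroacetyl group) gives the diazo enone under mild base and avoids the pyrazoline formation that threatens when an enoyl chloride is treated with diazomethane.

Step 14
Reactants: 21 chloroacetaldehyde dimethyl acetal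
Product: 24 methoxyacetylene, via chloro enol ether 22 (not isolated), via sodium methoxyacetylide 23 (not isolated)
Conditions: NaNH2 (3 equiv), liquid NH3, −33 °C; cold saturated aq. NaCl, −70 °C; distilled into a cold receiver and kept as a cold solution behind a shield
Reagents that add atoms: none
Why: Twofold base-induced elimination (methanol, then HCl) by NaNH2 in liquid NH3 gives the alkyne, which is held as its sodium acetylide until the cold aqueous quench releases the volatile ynol ether.

Step 15
Reactants: 20 (E)-1-diazo-3-(all-E-hexaprenyl)pent-3-en-2-one; 24 methoxyacetylene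
Product: 29 5-methoxy-2-methyl-3-(all-E-hexaprenyl)phenol, via vinylketene 25 (not isolated), via vinylcyclobutenone 26 (not isolated), via dienylketene 27 (not isolated), via cyclohexadienone 28 (not isolated)
Conditions: 24 (4 equiv), degassed ClCH2CH2Cl (0.3 M), sealed quartz pressure tube, hν (254 nm, low-pressure Hg lamp), 5–15 °C; then 80 °C, sealed
Reagents that add atoms: none
Why: Irradiation expels N2 from 20 and the alkenyl carbon C6 shifts from C4 to the carbene carbon C1 (photochemical Wolff rearrangement, new C1–C6 bond) to give vinylketene 25, across whose ketene C=C the electron-rich alkyne adds in a regiospecific [2+2] cycloaddition (C3–C4 and C2–C1 formed) to close the four-membered ring of 26. On warming, 26 reopens reversibly by 4π-electrocyclic cleavage of C4–C1 to dienylketene 27, and the isomer with C3 and C6 cis is drained by a thermal disrotatory 6π-electrocyclisation that forms C4–C5 and closes the six-membered carbocycle as cyclohexadienone 28, which tautomerises to phenol 29. The closest known reaction is the Danheiser benzannulation in its photochemical Wolff variant, which joins diazo enones of this type and alkoxyacetylenes to resorcinol monoethers and is here only applied to a substrate carrying a polyprenyl chain. No stereocentre survives, because the sp3 carbons of 26 and 28 are racemic and are erased by ring opening and enolisation. The selectivity needed is the orientation of the [2+2] step, and it is secured by the polarisation of the ynol ether, whose unsubstituted carbon is the nucleophile that bonds to the electrophilic ketene carbonyl carbon C4, so that the methoxy group ends meta and the ring hydrogen para to the phenol oxygen. Chemoselectivity over the six chain alkenes rests on the neutral medium free of Lewis acid, on their transparency at the wavelength used and on the excess of the far more ketenophilic alkyne, so the substituent pattern is fixed by connectivity and not by arene directing effects.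

Step 16
Reactants: 29 5-methoxy-2-methyl-3-(all-E-hexaprenyl)phenol
Product: 30 2-methoxy-5-methyl-6-(all-E-hexaprenyl)-1,4-benzoquinone (target)
Conditions: (KSO3)2NO (3 equiv), aq. KH2PO4 buffer, CH2Cl2/H2O, Bu4NHSO4 (cat.), rt
Reagents that add atoms: potassium nitrosodisulfonate, [K+].[K+].[O]N(S(=O)(=O)[O-])S(=O)(=O)[O-]
Why: In this Teuber oxidation the nitrosodisulfonate radical abstracts the phenolic hydrogen, a second equivalent couples at the free para carbon C1 and loss of imidodisulfonate gives the para-quinone, a course that is well established for 3-methoxyphenols with an open para position.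

**Compound list**

1 | (2E,6E)-farnesol | OC/C=C(\C)CC/C=C(\C)CCC=C(C)C | starting material
2 | (2E,6E)-farnesyl bromide | BrC/C=C(\C)CC/C=C(\C)CCC=C(C)C | intermediate
3 | (2E,6E)-farnesyl phenyl sulfone | O=S(=O)(c1ccccc1)C/C=C(\C)CC/C=C(\C)CCC=C(C)C | intermediate
4 | (2E,6E)-farnesyl tert-butyldimethylsilyl ether | CC(C)(C)[Si](C)(C)OC/C=C(\C)CC/C=C(\C)CCC=C(C)C | intermediate
5 | (2E,6E,10E)-12-hydroxyfarnesyl tert-butyldimethylsilyl ether | CC(C)(C)[Si](C)(C)OC/C=C(\C)CC/C=C(\C)CC/C=C(\C)CO | intermediate
6 | (2E,6E,10E)-12-bromofarnesyl tert-butyldimethylsilyl ether | CC(C)(C)[Si](C)(C)OC/C=C(\C)CC/C=C(\C)CC/C=C(\C)CBr | intermediate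
7 | α-lithiated (2E,6E)-farnesyl phenyl sulfone | [Li]C(/C=C(\C)CC/C=C(\C)CCC=C(C)C)S(=O)(=O)c1ccccc1 | intermediate (not isolated)
8 | all-E C30 allylic sulfone, tert-butyldimethylsilyl ether of 13-(phenylsulfonyl)hexaprenol (racemic at C13) | CC(C)(C)[Si](C)(C)OC/C=C(\C)CC/C=C(\C)CC/C=C(\C)CC(/C=C(\C)CC/C=C(\C)CCC=C(C)C)S(=O)(=O)c1ccccc1 | intermediate
9 | all-E hexaprenyl tert-butyldimethylsilyl ether | CC(C)(C)[Si](C)(C)OC/C=C(\C)CC/C=C(\C)CC/C=C(\C)CC/C=C(\C)CC/C=C(\C)CCC=C(C)C | intermediate
10 | all-E hexaprenol | OC/C=C(\C)CC/C=C(\C)CC/C=C(\C)CC/C=C(\C)CC/C=C(\C)CCC=C(C)C | intermediate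
11 | all-E hexaprenyl bromide | BrC/C=C(\C)CC/C=C(\C)CC/C=C(\C)CC/C=C(\C)CC/C=C(\C)CCC=C(C)C | intermediate
12 | diethyl (2-oxopropyl)phosphonate | CC(=O)CP(=O)(OCC)OCC | starting material
13 | sodium salt of diethyl (2-oxopropyl)phosphonate | [Na+].CC(=O)[CH-]P(=O)(OCC)OCC | intermediate (not isolated)
14 | diethyl [1-(all-E-hexaprenyl)-2-oxopropyl]phosphonate (racemic) | CC(=O)C(C/C=C(\C)CC/C=C(\C)CC/C=C(\C)CC/C=C(\C)CC/C=C(\C)CCC=C(C)C)P(=O)(OCC)OCC | intermediate
15 | acetaldehyde | CC=O | starting material
16 | sodium salt of 14 | [Na+].CC(=O)[C-](C/C=C(\C)CC/C=C(\C)CC/C=C(\C)CC/C=C(\C)CC/C=C(\C)CCC=C(C)C)P(=O)(OCC)OCC | intermediate (not isolated)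
17 | (E)-3-(all-E-hexaprenyl)pent-3-en-2-one | CC(=O)/C(C/C=C(\C)CC/C=C(\C)CC/C=C(\C)CC/C=C(\C)CC/C=C(\C)CCC=C(C)C)=C/C | intermediate
18 | cross-conjugated lithium enolate of 17 | [Li+].C=C([O-])/C(C/C=C(\C)CC/C=C(\C)CC/C=C(\C)CC/C=C(\C)CC/C=C(\C)CCC=C(C)C)=C/C | intermediate (not isolated)
19 | (E)-1,1,1-trifluoro-5-(all-E-hexaprenyl)hept-5-ene-2,4-dione | O=C(CC(=O)/C(C/C=C(\C)CC/C=C(\C)CC/C=C(\C)CC/C=C(\C)CC/C=C(\C)CCC=C(C)C)=C/C)C(F)(F)F | intermediate
20 | (E)-1-diazo-3-(all-E-hexaprenyl)pent-3-en-2-one | [N-]=[N+]=CC(=O)/C(C/C=C(\C)CC/C=C(\C)CC/C=C(\C)CC/C=C(\C)CC/C=C(\C)CCC=C(C)C)=C/C | intermediate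
21 | chloroacetaldehyde dimethyl acetal | COC(CCl)OC | starting material
22 | 1-chloro-2-methoxyethene (E/Z mixture) | COC=CCl | intermediate (not isolated)
23 | sodium methoxyacetylide | [Na+].[C-]#COC | intermediate (not isolated)
24 | methoxyacetylene | COC#C | intermediate
25 | (E)-3-(all-E-hexaprenyl)penta-1,3-dien-1-one (vinylketene) | O=C=C/C(C/C=C(\C)CC/C=C(\C)CC/C=C(\C)CC/C=C(\C)CC/C=C(\C)CCC=C(C)C)=C/C | intermediate (not isolated)
26 | 3-methoxy-4-[(E)-1-(all-E-hexaprenyl)prop-1-enyl]cyclobut-2-en-1-one (racemic) | COC1=CC(=O)C1/C(C/C=C(\C)CC/C=C(\C)CC/C=C(\C)CC/C=C(\C)CC/C=C(\C)CCC=C(C)C)=C/C | intermediate (not isolated)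
27 | 3-methoxy-5-(all-E-hexaprenyl)hepta-1,3,5-trien-1-one (dienylketene, ketene carbon and C6 cis) | O=C=C/C(OC)=C\C(C/C=C(\C)CC/C=C(\C)CC/C=C(\C)CC/C=C(\C)CC/C=C(\C)CCC=C(C)C)=C\C | intermediate (not isolated)
28 | 3-methoxy-6-methyl-5-(all-E-hexaprenyl)cyclohexa-2,4-dien-1-one (racemic) | COC1=CC(=O)C(C)C(C/C=C(\C)CC/C=C(\C)CC/C=C(\C)CC/C=C(\C)CC/C=C(\C)CCC=C(C)C)=C1 | intermediate (not isolated)
29 | 5-methoxy-2-methyl-3-(all-E-hexaprenyl)phenol | COc1cc(O)c(C)c(C/C=C(\C)CC/C=C(\C)CC/C=C(\C)CC/C=C(\C)CC/C=C(\C)CCC=C(C)C)c1 | intermediate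
30 | 2-methoxy-5-methyl-6-(all-E-hexaprenyl)-1,4-benzoquinone | COC1=CC(=O)C(C)=C(C/C=C(\C)CC/C=C(\C)CC/C=C(\C)CC/C=C(\C)CC/C=C(\C)CCC=C(C)C)C1=O | target

**Step count and risks**

Total step count: 16. Longest linear sequence: 13 steps (steps 3, 4, 5, 6, 7, 8, 9, 10, 11, 12, 13, 15, 16).

Steps most likely to fail:

1. Step 15. The photogenerated keto carbene may be intercepted before the Wolff shift by cyclopropanation of the nearest chain alkene, which lies in range for a bicyclo[3.1.0]hexanone. The volatile alkyne may also escape from solution, so that the vinylketene dimerises, or prolonged irradiation may degrade the electron-rich product. The fallback gives up de novo ring construction and attaches the chain to a preformed quinone. It sets out from 11 and returns at 30. Treatment of 11 with Bu3SnLi in THF at −78 °C should give all-E hexaprenyl(tributyl)stannane F1. Allylation of commercial 2-methoxy-5-methyl-1,4-benzoquinone (COC1=CC(=O)C(C)=CC1=O) with F1 and BF3·OEt2 in CH2Cl2 at −78 °C should then proceed by addition at the C1 carbonyl, which the methoxy group does not deactivate, followed by allyl shift to its only unsubstituted neighbour C6. After aqueous KF work-up this should give 2-methoxy-5-methyl-6-(all-E-hexaprenyl)benzene-1,4-diol F2, which Ag2O in Et2O oxidises to 30. In this fallback regiocontrol rests on the electronic bias of the quinone rather than on connectivity.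

2. Step 12. Deprotonation may take place at the γ-methyl group or at the doubly allylic chain CH2 instead of the acetyl methyl group, or the enolate may add to unreacted enone. The trifluoroacetyl group would then end on the wrong carbon or oligomers would form. The fallback needs no ketone enolate and builds the diazo ketone by acylation of diazomethane. It sets out from 11 and returns at 20. Alkylation of the sodium salt of triethyl phosphonoacetate (NaH, THF) with 11 should give triethyl 2-(all-E-hexaprenyl)phosphonoacetate F3. Horner–Wadsworth–Emmons reaction of F3 with 15 (NaH, THF) should give ethyl (E)-2-(all-E-hexaprenyl)but-2-enoate F4, and LiOH in THF/MeOH/H2O should give (E)-2-(all-E-hexaprenyl)but-2-enoic acid F5. Activation with i-BuOCOCl and Et3N in THF at −15 °C gives the isobutyl carbonic mixed anhydride F6, which excess ethereal CH2N2 at 0 °C converts into 20 without exposing the chain to HCl.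

3. Step 11. The hindered, doubly stabilised phosphonate anion may add only slowly while the enolisable aldehyde is consumed by self-aldol condensation, or the β-hydroxy phosphonate adduct may revert instead of eliminating. The fallback makes the enone by reduction and elimination of a β-diketone instead of by olefination. It sets out from 11 and returns at 17. C-alkylation of pentane-2,4-dione with 11 (K2CO3, acetone, rt) should give 3-(all-E-hexaprenyl)pentane-2,4-dione F7. Mono-reduction with a limiting amount of NaBH4 in EtOH at −20 °C should give 4-hydroxy-3-(all-E-hexaprenyl)pentan-2-one F8. Mesylation (MsCl, Et3N, CH2Cl2, 0 °C) gives the methanesulfonate F9, and DBU then eliminates it by an E1cB pathway toward the acidic α-carbon to give 17.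

**Further compounds**

F1 | step 15 | all-E hexaprenyl(tributyl)stannane | CCCC[Sn](CCCC)(CCCC)C/C=C(\C)CC/C=C(\C)CC/C=C(\C)CC/C=C(\C)CC/C=C(\C)CCC=C(C)C
F2 | step 15 | 2-methoxy-5-methyl-6-(all-E-hexaprenyl)benzene-1,4-diol | COc1cc(O)c(C)c(C/C=C(\C)CC/C=C(\C)CC/C=C(\C)CC/C=C(\C)CC/C=C(\C)CCC=C(C)C)c1O
F3 | step 12 | triethyl 2-(all-E-hexaprenyl)phosphonoacetate | CCOC(=O)C(C/C=C(\C)CC/C=C(\C)CC/C=C(\C)CC/C=C(\C)CC/C=C(\C)CCC=C(C)C)P(=O)(OCC)OCC
F4 | step 12 | ethyl (E)-2-(all-E-hexaprenyl)but-2-enoate | CCOC(=O)/C(C/C=C(\C)CC/C=C(\C)CC/C=C(\C)CC/C=C(\C)CC/C=C(\C)CCC=C(C)C)=C/C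
F5 | step 12 | (E)-2-(all-E-hexaprenyl)but-2-enoic acid | OC(=O)/C(C/C=C(\C)CC/C=C(\C)CC/C=C(\C)CC/C=C(\C)CC/C=C(\C)CCC=C(C)C)=C/C
F6 | step 12 | isobutyl carbonic mixed anhydride of (E)-2-(all-E-hexaprenyl)but-2-enoic acid | CC(C)COC(=O)OC(=O)/C(C/C=C(\C)CC/C=C(\C)CC/C=C(\C)CC/C=C(\C)CC/C=C(\C)CCC=C(C)C)=C/C
F7 | step 11 | 3-(all-E-hexaprenyl)pentane-2,4-dione | CC(=O)C(C/C=C(\C)CC/C=C(\C)CC/C=C(\C)CC/C=C(\C)CC/C=C(\C)CCC=C(C)C)C(C)=O
F8 | step 11 | 4-hydroxy-3-(all-E-hexaprenyl)pentan-2-one | CC(=O)C(C/C=C(\C)CC/C=C(\C)CC/C=C(\C)CC/C=C(\C)CC/C=C(\C)CCC=C(C)C)C(C)O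
F9 | step 11 | 4-(methanesulfonyloxy)-3-(all-E-hexaprenyl)pentan-2-one | CC(=O)C(C/C=C(\C)CC/C=C(\C)CC/C=C(\C)CC/C=C(\C)CC/C=C(\C)CCC=C(C)C)C(C)OS(C)(=O)=O
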